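**The stall.** Start from the stop. The flask delta is the asked flask followed so far, and its target climbs and then almost halts.

| setting | delta | zeta | flask |
|---|---|---|---|
| starting material | 12 mM | 6 mM | 12 mM |
| second substrate | 12 mM | 12 mM | 12.0 mM |
| coupling partner | 12 mM | 12 mM | 12.0 mM |
| free catalyst | 1.1 mM | 1.1 mM | 1.1 mM |
| remark | the very flask that is asked about, followed so far | run made earlier |  |
| time |  |  | 5.0 h |

- delta (time / min: target / %): 20.0: 5.5; 30.0: 7.0; 50.0: 10.6; 80.0: 12.6; 150: 15.6; 240: 16.7
- zeta (time / min: target / %): 5.00: 2.0; 10.0: 3.2; 15.0: 5.7; 20.0: 6.9; 25.0: 7.6; 30.0: 8.6

(each reading ± 0.5 percentage points)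

- summer: at 5.0 h add free catalyst, 100% of the amount charged, then wait 5.0 h
- autumn: at 5.0 h add coupling partner, 50.0% of the amount charged, then wait 5.0 h
- dusk: change nothing and wait 5.0 h more
- winter: at 5.0 h take out 90% of the target then present, then wait 5.0 h

- target that was removed still counts
- additions bring no volume worth counting

1. target, in percent of the starting material first charged, at 5.0 h
2. the option that brings most further target ("none" if no option brings more than 2 percentage points) (summer / autumn / dusk / winter / none)
3. target present, with what was taken out counted in, in percent of the starting material first charged, after autumn
4. target present, with what was taken out counted in, in percent of the starting material first charged, after winter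

**Frozen reagent.** Delta gains 3 percentage points in the 70.0 min up to 150 min, then 1.1 points in the next 90.0 min, so the rate read off these readings falls by a factor of about 3.51, a ratio that carries their scatter. By 240 min target in delta accounts for 16.7% of the starting material, so starting material can be frozen as nearly constant, and target is better counted against catalyst. At 240 min delta stands at N = 1.82, the turnover number: target formed per catalyst charged, both in mM.

**The bracket.** From below, the readings of delta rise throughout, so the reckoning here takes the last one, 16.7%, as the floor at 5.0 h. From above, the earlier rate held to 5.0 h gives 19.3%. The later, lower rate tightens this to 17.4%. That bracket is 0.70 points wide against a scatter of 0.5 points per reading, so the hand stops there. Summer brings a fresh charge of catalyst, and at the same N that charge is worth 17 points. Autumn and winter bring no catalyst, so this reckoning expects them to stay close to 17.4% and commits to summer.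

**The forecast.** It gives 17.5%, with a range of 16.7% to 18.4%. That is 0.100 points above the upper bound, an excess less than the scatter. It names summer, with 18.5% after autumn and 28% after winter, the latter in a range of 18% to 33%. Its ground for winter: “Removing target helps only if sequestration is the cause, so that range is wide.”

**The result.** The flask gives 17.4% at 5.0 h, level with the upper bound. The best option is summer, gaining 9 points. Autumn ends at 18.3% and winter at 17.7%, so the forecast for winter stands 10 points high.

    catalyst intermediate B → spent catalyst (k = 7.20 × 10⁻⁴ s⁻¹)
    starting material + free catalyst ⇌ catalyst intermediate A (K = 73.0 M⁻¹, k = 6.10 M⁻¹ s⁻¹)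
    coupling partner + catalyst intermediate A → free catalyst + target (k = 0.170 M⁻¹ s⁻¹)
    coupling partner + catalyst intermediate B → free catalyst + second product (k = 0.410 M⁻¹ s⁻¹)
    second substrate + free catalyst ⇌ catalyst intermediate B (K = 190 M⁻¹, k = 0.650 M⁻¹ s⁻¹)

**Counting again.** By 300 min the flask holds 97.6% of the catalyst charged as spent catalyst. N there is 1.90, and the fresh catalyst of summer gains 9 points, less than the 17 points reckoned at constant N. The neighbour charged with 48 mM of coupling partner reaches 95.8% target, which is N = 10.4, with 50.5% of its catalyst spent.

The runs were computed with made-up constants, and the scatter is random.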